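In pyran numbering (O1, C2 methyl, C3 formyl, C4 acetate arm, C5 methyl ester, C6), the atoms O1–C6=C5(CO2Me)–C4–CH2–C(=O)–O are the ring of a 5-carbomethoxy-3,4-dihydro-2-pyranone, and C2, C3, the methyl and the formyl carbon are a crotonaldehyde unit. O1 can therefore act first as the leaving group of an enol lactone and then as the nucleophile that closes the dihydropyran.
Cuts, in order: the two aryl O–Si bonds; then, together, the hydroxytyrosyl ester C–O bond and the O1–C2 bond; then C4–C5 and the lactone C–O bond (carbene-catalysed enol ester rearrangement); then the enol ester O–C6 bond (dienoic acid plus methyl propiolate) and the C3–C4 bond (Heck coupling of a 2-bromocrotonaldehyde acetal with methyl acrylate).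
Forward: the chain is assembled from crotonaldehyde, methyl acrylate and methyl propiolate, the dihydropyranone ring is made first, and the key step opens it with silyl-protected hydroxytyrosol and closes the dihydropyran through the same oxygen while the side chain is attached; the arene is bought.
Stereochemistry: C4 (S) comes from a chiral triazolylidene catalyst; C2 (S) is relayed from C4 by allylic 1,3-strain of the (E)-ethylidene during ring closure; C3 (S) is settled by equilibrating protonation (formyl trans to the C4 arm, cis to the C2 methyl).
Key step: step 10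

Assumption: the facial sense of the aminoindanol-derived triazolylidene on this enol ester is taken to be that of the (5aS,10bR) salt; if the first run shows the opposite sense, the commercial (5aR,10bS) antipode is used with no other change.

Step 1
Reactants: 1 (E)-crotonaldehyde
Product: 3 (Z)-2-bromobut-2-enal, via 2,3-dibromobutanal 2 (not isolated)
Conditions: Br2 (1.0 equiv), CH2Cl2, 0 °C; then Et3N (1.2 equiv), 0 °C to rt
Reagents that add atoms: bromine BrBr
Why: Bromination–dehydrobromination: anti addition of bromine to the enal, then amine-induced E1cB loss of HBr from the α-bromo aldehyde, should give the α-bromo enal as the more stable Z isomer with methyl trans to formyl.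

Step 2
Reactants: 3 (Z)-2-bromobut-2-enal
Product: 4 (Z)-2-bromo-1,1-dimethoxybut-2-ene
Conditions: HC(OMe)3, MeOH, p-toluenesulfonic acid monohydrate (2 mol%), rt; Et3N quench
Reagents that add atoms: trimethyl orthoformate COC(OC)OC; methanol CO
Why: Acid-catalysed acetalisation, driven by the orthoformate as water scavenger, should mask the formyl group (which would otherwise be attacked by the carbene of step 6 and act as a Michael acceptor) without touching the bromoalkene geometry.

Step 3
Reactants: 4 (Z)-2-bromo-1,1-dimethoxybut-2-ene; 5 methyl acrylate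
Product: 6 methyl (2E,4E)-4-(dimethoxymethyl)hexa-2,4-dienoate
Conditions: Pd(OAc)2 (5 mol%), P(o-tol)3 (10 mol%), Et3N, MeCN, 80 °C
Reagents that add atoms: none
Why: Mizoroki–Heck reaction: oxidative addition of the vinyl bromide to zerovalent palladium, syn carbopalladation of the acrylate and syn β-hydride elimination should give the (2E)-dienoate with the bromoalkene geometry retained.

Step 4
Reactants: 6 methyl (2E,4E)-4-(dimethoxymethyl)hexa-2,4-dienoate
Product: 7 (2E,4E)-4-(dimethoxymethyl)hexa-2,4-dienoic acid
Conditions: LiOH·H2O, THF/H2O (3:1), 0 °C to rt; then AcOH to pH 5, 0 °C, EtOAc extraction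
Reagents that add atoms: lithium hydroxide [Li+].[OH-]
Why: Saponification of the methyl ester with hydroxide, to which the acetal is inert, followed by release of the acid with acetic acid alone (self-buffering, no strong acid) should give the dienoic acid with the aldehyde still masked.

Step 5
Reactants: 7 (2E,4E)-4-(dimethoxymethyl)hexa-2,4-dienoic acid; 8 methyl propiolate
Product: 9 (E)-3-methoxy-3-oxoprop-1-en-1-yl (2E,4E)-4-(dimethoxymethyl)hexa-2,4-dienoate
Conditions: N-methylmorpholine (10 mol%), CH2Cl2, 0 °C to rt
Reagents that add atoms: none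
Why: Tertiary-amine-catalysed conjugate addition of a carboxylic acid to an ynoate (the amine adds to the propiolate and is displaced by the carboxylate) is a standard route to (E)-β-acyloxyacrylates and needs neither water nor strong acid.

Step 6
Reactants: 9 (E)-3-methoxy-3-oxoprop-1-en-1-yl (2E,4E)-4-(dimethoxymethyl)hexa-2,4-dienoate
Product: 10 methyl (4S)-4-[(2E)-1,1-dimethoxybut-2-en-2-yl]-2-oxo-3,4-dihydro-2H-pyran-5-carboxylate
Conditions: (5aS,10bR)-5a,10b-dihydro-2-(2,4,6-trimethylphenyl)-4H,6H-indeno[2,1-b][1,2,4]triazolo[4,3-d][1,4]oxazinium tetrafluoroborate (10 mol%), KN(SiMe3)2 (8 mol%), toluene, rt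
Reagents that add atoms: none
Why: Carbene-catalysed rearrangement of an α,β-unsaturated enol ester: the triazolylidene cleaves 9 into a dienoyl azolium and the formylacetate enolate, which recombine by 1,4-addition at the β-carbon (C4–C5 bond) and O-acylation (lactone C–O bond, catalyst released), and the indane-fused chiral backbone shields one face of the acyl azolium so that C4 is formed as S.

Step 7
Reactants: 10 methyl (4S)-4-[(2E)-1,1-dimethoxybut-2-en-2-yl]-2-oxo-3,4-dihydro-2H-pyran-5-carboxylate
Product: 11 methyl (4S)-4-[(2E)-1-oxobut-2-en-2-yl]-2-oxo-3,4-dihydro-2H-pyran-5-carboxylate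
Conditions: pyridinium p-toluenesulfonate (10 mol%), acetone/H2O (20:1), rt
Reagents that add atoms: water O
Why: Acid-catalysed acetal hydrolysis is fast for an α,β-unsaturated dimethyl acetal because the oxocarbenium ion is allyl-stabilised, so buffered pyridinium catalysis should free the enal while the enol lactone and the C4 stereocenter (its hydrogen is not conjugated to either carbonyl) survive.

Step 8
Reactants: 12 hydroxytyrosol
Product: 13 tert-butyl{2-[3,4-bis(tert-butyldimethylsilyloxy)phenyl]ethoxy}dimethylsilane
Conditions: TBSCl (3.5 equiv), imidazole (7 equiv), DMF, rt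
Reagents that add atoms: tert-butyldimethylsilyl chloride CC(C)(C)[Si](C)(C)Cl
Why: Exhaustive silylation of the two phenols and the primary alcohol with the silyl chloride and imidazole is routine silyl ether formation.

Step 9
Reactants: 13 tert-butyl{2-[3,4-bis(tert-butyldimethylsilyloxy)phenyl]ethoxy}dimethylsilane
Product: 14 2-[3,4-bis(tert-butyldimethylsilyloxy)phenyl]ethanol
Conditions: (±)-camphor-10-sulfonic acid (10 mol%), MeOH/CH2Cl2 (1:1), 0 °C
Reagents that add atoms: none
Why: Acid-catalysed methanolysis cleaves a primary alkyl silyl ether much faster than aryl silyl ethers, whose oxygen is less basic, so only the primary alcohol should be freed.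

Step 10
Reactants: 11 methyl (4S)-4-[(2E)-1-oxobut-2-en-2-yl]-2-oxo-3,4-dihydro-2H-pyran-5-carboxylate; 14 2-[3,4-bis(tert-butyldimethylsilyloxy)phenyl]ethanol
Product: 17 methyl (2S,3S,4S)-4-(2-{2-[3,4-bis(tert-butyldimethylsilyloxy)phenyl]ethoxy}-2-oxoethyl)-3-formyl-2-methyl-3,4-dihydro-2H-pyran-5-carboxylate, via ring-opened formylacetate enol 15 (not isolated), via pyran enol 16 (not isolated)
Conditions: 4-(dimethylamino)pyridine (20 mol%), 14 (1.1 equiv), CH2Cl2, 4 Å molecular sieves, rt; pH 7 phosphate buffer quench
Reagents that add atoms: none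
Why: Proposed new method: the aminopyridine attacks the lactone carbonyl of 11 (a vinylogous anhydride and the only activated acyl group present) and passes the acyl group to the primary alcohol of 14, which forms the ester C–O bond, opens the dihydropyranone and frees O1 as the enolate of a formylacetate (15); O1, held cis to C4 on the C5=C6 bond, then adds to the methyl-bearing β-carbon of the ethylidene enal in a 6-endo-trig oxa-Michael closure that forms the O1–C2 bond and the dihydropyran (16), and the aldehyde enolate so formed is protonated at C3. The closest known reaction types are the alcoholysis of enol esters and enol lactones as irreversible acyl donors and the oxa-Michael closure of ring-opened secoiridoid aglycones, which have not been run as one acyl-transfer-triggered cascade. C2 is controlled by the C4 stereocenter through allylic 1,3-strain: the ethylidene methyl is cis to C4, so the C4–H bond lies in the alkene plane and O1 can reach C2 only on the face that leaves the methyl trans to the acetate arm (2S from 4S). C3 is controlled thermodynamically, since reversible enolisation of the β-alkoxy aldehyde under the amine should settle on the half-chair with the C4 arm pseudoaxial, the formyl group axial and trans to it, and the methyl equatorial (3S). The step needs O-acylation of the alcohol ahead of conjugate addition to the enal and ahead of any phenol acylation, which the high acyl-donor reactivity of the enol lactone under nucleophilic catalysis, the silylated phenols and the aprotic medium should secure. Attack through carbon would need a four-membered ring and hemiacetal formation at the formyl carbon is reversible, so both alternatives should drain into the pyran.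

Step 11
Reactants: 17 methyl (2S,3S,4S)-4-(2-{2-[3,4-bis(tert-butyldimethylsilyloxy)phenyl]ethoxy}-2-oxoethyl)-3-formyl-2-methyl-3,4-dihydro-2H-pyran-5-carboxylate
Product: 18 methyl (2S,3S,4S)-4-{2-[2-(3,4-dihydroxyphenyl)ethoxy]-2-oxoethyl}-3-formyl-2-methyl-3,4-dihydro-2H-pyran-5-carboxylate (CNP0172886.2)
Conditions: Et3N·3HF (excess), THF, 0 °C to rt
Reagents that add atoms: none
Why: Fluoride cleavage of aryl silyl ethers with the mildly acidic amine–HF complex should free the catechol without any free base, so that neither C3 epimerisation, retro-oxa-Michael opening nor catechol oxidation is expected.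

Compound list
1 | (E)-crotonaldehyde [(E)-but-2-enal] | C/C=C/C=O | starting material
2 | (2RS,3SR)-2,3-dibromobutanal (racemic anti-addition product, one enantiomer drawn) | C[C@H](Br)[C@H](Br)C=O | intermediate
3 | (Z)-2-bromobut-2-enal | C/C=C(\Br)C=O | intermediate
4 | (Z)-2-bromo-1,1-dimethoxybut-2-ene | C/C=C(\Br)C(OC)OC | intermediate
5 | methyl acrylate | C=CC(=O)OC | starting material
6 | methyl (2E,4E)-4-(dimethoxymethyl)hexa-2,4-dienoate | C/C=C(\C=C\C(=O)OC)C(OC)OC | intermediate
7 | (2E,4E)-4-(dimethoxymethyl)hexa-2,4-dienoic acid | C/C=C(\C=C\C(=O)O)C(OC)OC | intermediate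
8 | methyl propiolate | C#CC(=O)OC | starting material
9 | (E)-3-methoxy-3-oxoprop-1-en-1-yl (2E,4E)-4-(dimethoxymethyl)hexa-2,4-dienoate | C/C=C(\C=C\C(=O)O/C=C/C(=O)OC)C(OC)OC | intermediate
10 | methyl (4S)-4-[(2E)-1,1-dimethoxybut-2-en-2-yl]-2-oxo-3,4-dihydro-2H-pyran-5-carboxylate | COC(=O)C1=COC(=O)C[C@H]1/C(=C\C)C(OC)OC | intermediate
11 | methyl (4S)-4-[(2E)-1-oxobut-2-en-2-yl]-2-oxo-3,4-dihydro-2H-pyran-5-carboxylate | COC(=O)C1=COC(=O)C[C@H]1/C(=C\C)C=O | intermediate
12 | hydroxytyrosol [2-(3,4-dihydroxyphenyl)ethanol] | OCCc1ccc(O)c(O)c1 | starting material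
13 | tert-butyl{2-[3,4-bis(tert-butyldimethylsilyloxy)phenyl]ethoxy}dimethylsilane | CC(C)(C)[Si](C)(C)OCCc1ccc(O[Si](C)(C)C(C)(C)C)c(O[Si](C)(C)C(C)(C)C)c1 | intermediate
14 | 2-[3,4-bis(tert-butyldimethylsilyloxy)phenyl]ethanol | OCCc1ccc(O[Si](C)(C)C(C)(C)C)c(O[Si](C)(C)C(C)(C)C)c1 | intermediate
15 | 2-[3,4-bis(tert-butyldimethylsilyloxy)phenyl]ethyl (3S,4E)-4-formyl-3-[(E)-3-hydroxy-1-methoxy-1-oxoprop-2-en-2-yl]hex-4-enoate (ring-opened formylacetate enol) | COC(=O)/C(=C/O)[C@@H](CC(=O)OCCc1ccc(O[Si](C)(C)C(C)(C)C)c(O[Si](C)(C)C(C)(C)C)c1)/C(=C\C)C=O | intermediate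
16 | methyl (2S,4S)-4-(2-{2-[3,4-bis(tert-butyldimethylsilyloxy)phenyl]ethoxy}-2-oxoethyl)-3-(hydroxymethylidene)-2-methyl-3,4-dihydro-2H-pyran-5-carboxylate (pyran enol) | COC(=O)C1=CO[C@@H](C)C(=CO)[C@@H]1CC(=O)OCCc1ccc(O[Si](C)(C)C(C)(C)C)c(O[Si](C)(C)C(C)(C)C)c1 | intermediate
17 | methyl (2S,3S,4S)-4-(2-{2-[3,4-bis(tert-butyldimethylsilyloxy)phenyl]ethoxy}-2-oxoethyl)-3-formyl-2-methyl-3,4-dihydro-2H-pyran-5-carboxylate | COC(=O)C1=CO[C@@H](C)[C@@H](C=O)[C@@H]1CC(=O)OCCc1ccc(O[Si](C)(C)C(C)(C)C)c(O[Si](C)(C)C(C)(C)C)c1 | intermediate
18 | methyl (2S,3S,4S)-4-{2-[2-(3,4-dihydroxyphenyl)ethoxy]-2-oxoethyl}-3-formyl-2-methyl-3,4-dihydro-2H-pyran-5-carboxylate (CNP0172886.2) | COC(=O)C1=CO[C@@H](C)[C@@H](C=O)[C@@H]1CC(=O)OCCc1ccc(O)c(O)c1 | target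

Total step count: 11.
Longest linear sequence: 9 steps (steps 1 to 7, then 10 and 11, from crotonaldehyde); the alcohol branch (steps 8 and 9) joins at step 10.

Steps most likely to fail

1. Step 10 (the proposed cascade). The alcohol or the amine catalyst may add to the exposed enal (conjugate addition or hemiacetal formation) faster than acyl transfer occurs, or the sequence may stall after ring opening and lose material through the free enol aldehyde. The fallback uses known chemistry, sets out from acetal lactone 10 and alcohol 14 and comes back at 17. The lactone is opened with 14 and 4-(dimethylamino)pyridine while the enal is still masked, an ordinary alcoholysis of an enol lactone, to give 2-[3,4-bis(tert-butyldimethylsilyloxy)phenyl]ethyl (3S,4E)-4-(dimethoxymethyl)-3-[(E)-3-hydroxy-1-methoxy-1-oxoprop-2-en-2-yl]hex-4-enoate F1. The acetal is then hydrolysed with pyridinium p-toluenesulfonate in wet acetone, which delivers 15 as a discrete compound. Compound 15 is closed to 17 by the oxa-Michael addition known for ring-opened secoiridoid aglycones, with a short final exposure to Et3N to equilibrate C3 if that is needed.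

2. Step 6. Acyl transfer from the enol ester to the chiral triazolylidene, which is less nucleophilic than the imidazolylidenes usually used for this rearrangement, may be too slow for the acyl azolium to form and the catalyst to turn over. The fallback sets out from dienoate 6 and comes back at 10, generating the same acyl azolium by oxidation instead of acyl transfer. Reduction of 6 with i-Bu2AlH (CH2Cl2, −78 °C) should give (2E,4E)-4-(dimethoxymethyl)hexa-2,4-dien-1-ol F2, and MnO2 oxidation (CH2Cl2, rt) should give (2E,4E)-4-(dimethoxymethyl)hexa-2,4-dienal F3. F3 is then annulated with methyl 3-oxopropanoate (commercial as its sodium enolate) under the same triazolium salt, a catalytic base and stoichiometric 3,3',5,5'-tetra-tert-butyl-4,4'-diphenoquinone. This is the established oxidative carbene route from enals and 1,3-dicarbonyl-type enols to 3,4-dihydropyran-2-ones and should deliver 10 directly.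

3. Step 3. Oxidative addition into the hindered trisubstituted bromoalkene may be slow, the alkene geometry may erode through reversible hydridopalladium addition, and the Lewis-acidic divalent palladium salt may ionise the acetal at 80 °C. The fallback sets out from bromide 4 and comes back at 6. It is a Suzuki–Miyaura coupling of 4 with commercial methyl (E)-3-(4,4,5,5-tetramethyl-1,3,2-dioxaborolan-2-yl)acrylate (Pd(PPh3)4, K3PO4, dioxane/H2O, 60 °C), in which both alkene geometries are fixed in the partners and no β-hydride elimination is involved. No new compound arises on this detour (entry F0).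

Further compounds
F1 | step 10 | 2-[3,4-bis(tert-butyldimethylsilyloxy)phenyl]ethyl (3S,4E)-4-(dimethoxymethyl)-3-[(E)-3-hydroxy-1-methoxy-1-oxoprop-2-en-2-yl]hex-4-enoate | COC(=O)/C(=C/O)[C@@H](CC(=O)OCCc1ccc(O[Si](C)(C)C(C)(C)C)c(O[Si](C)(C)C(C)(C)C)c1)/C(=C\C)C(OC)OC
F2 | step 6 | (2E,4E)-4-(dimethoxymethyl)hexa-2,4-dien-1-ol | C/C=C(\C=C\CO)C(OC)OC
F3 | step 6 | (2E,4E)-4-(dimethoxymethyl)hexa-2,4-dienal | C/C=C(\C=C\C=O)C(OC)OC
F0 | step 3 | none | none
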